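## Analysis of the target

Shanciguol (11) is an achiral pentaphenol, C28H26O5, built on a bibenzyl. Ring A, a resorcinol, is joined through a CH2–CH2 bridge to ring C (a 3-hydroxyphenyl group) and carries two 4-hydroxybenzyl groups (the two rings B). Ring A bears OH at C1 and C3, H at C2, the benzyl groups at C4 and C6 and the arylethyl chain at C5; a mirror plane through C2 and C5 makes the two benzyl arms equivalent. There is no stereocentre and no ring to close, so the task is to place three carbon substituents on the adjacent carbons C4, C5 and C6 of an electron-rich ring. The sensitive groups are the five free phenols (air oxidation, incompatible with organometallic reagents) and the two diarylmethane links on the resorcinol ring, which strong acid can cleave or shift by retro-Friedel–Crafts reaction. The difficulty is C5: C4 and C6 are ortho/para to both oxygens and are natural nucleophilic sites, whereas C5 is meta to both oxygens and wedged between the two benzyl groups, out of reach of electrophilic substitution. The strategy rests on the fact that oxidation of ring A at C4 to a para-quinol methyl ether turns C1 into a carbonyl group and C5 into the β-carbon of the enone C5=C6–C1=O, while the other β-carbon, C3, is masked by its methoxy group as a vinylogous ester. The stereocentres that appear in the dearomatised intermediates (C4, C5, C6) vanish when ring A is rearomatised.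

## Retrosynthetic reasoning

**11 from 10.** The four O–CH3 bonds are cut last. Free phenols would quench the organometallic reagents and would be attacked by the oxidant used for dearomatisation, so all but one oxygen travel as methyl ethers, which survive every step and fall in one operation. The single free hydroxyl of 10 at C1 is the one that rearomatisation leaves behind.

**10 from 4 and 6.** The bond between C5 of ring A and the first bridge carbon is cut. The C4 and C6 benzyl bonds can be made by ordinary aromatic chemistry, but the C5 bond cannot. Cutting inside the bridge instead would still leave a carbon substituent at C5 with the same problem. In dienone 4, C5 is an enone β-carbon and accepts the chain as a nucleophile. The forward reaction must deliver the organocopper reagent 7 (made from 6) to C5 only, not to C3 or the carbonyl carbon. The adduct, held first as silyl dienol ether 8 and then as ketone 9, must lose the C4 methoxy group and the C5 hydrogen to return to the arene.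

**4 from 3.** The C4–OCH3 bond is cut. This methoxy group is a traceless activator: it is added when the free phenol of 3 is oxidised at the para carbon and leaves again in the key step. The monomethyl ether pattern of 3 has two jobs. The free C1 hydroxyl fixes the site of dearomatisation at C4, and the C3 methyl ether becomes the donor that closes C3 to nucleophiles.

**3 from 1 and 2.** Both ring A–CH2 bonds at C4 and C6 are cut. These carbons are ortho/para to both oxygens of 1, so the benzylic cation from alcohol 2 should be taken up there twice. The symmetric dibenzyl core thus comes in one step from two cheap compounds.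

**6 from 5.** The C–Mg bond is cut. Bromide 5 already holds ring C and both bridge carbons, so no further carbon–carbon bond is needed on that side.

## Alternatives that were turned down

**Alternative 1:** Both benzyl arms are cut at the ketone oxidation level, each on either side of a carbonyl carbon. In the forward sense, the dibromide A1 (the methylated bibenzyl core with bromine at C4 and C6) reacts twice with 4-methoxyphenylboronic acid A2 and carbon monoxide A3 under Pd(OAc)2 and di(1-adamantyl)butylphosphine, a two-fold carbonylative Suzuki–Miyaura coupling that gives the bis(diaryl ketone) A4.
- For it: four C–C bonds form in one operation, the symmetry is used in both directions, and the positions are fixed by the C–Br bonds. On regiochemical certainty it is stronger than the Friedel–Crafts benzylation of step 1. The C5 problem is avoided because the chain is present before the arms arrive.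
- Against it: each C–Br bond of A1 lies between a methoxy group and the arylethyl chain. Oxidative addition and acyl transfer at such doubly ortho-substituted positions are slow, and direct biaryl coupling without CO uptake competes; this must be overcome twice. A4 is also at the wrong oxidation level, so two diaryl ketones must be reduced to CH2 before demethylation, and A1 itself needs about three steps.
- Comparison: roughly seven steps with pressurised toxic gas, against five steps with no redox correction. The chosen route gives up the fixed regiochemistry of a cross-coupling for a much shorter sequence.

**Alternative 2:** The two bonds of the bridge, C5–CH2 and CH–ring C, are cut together. In the forward sense, the ring A C5 triflate A5 reacts with the vinylboron ate complex A6, which carries the ring C aryl group on boron, under Pd(OAc)2 and a racemic MandyPhos-type bisphosphine. The arylpalladium species of divalent palladium activates the vinyl group, the aryl group shifts from boron to the adjacent carbon while ring A is delivered to the terminal carbon, and the benzylic boronate A7 results.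
- For it: it is a modular three-component coupling that makes both bridge bonds at once and fixes the attachment at C5 through the triflate. Its step count is about the same as that of the chosen route, and on modularity it is stronger.
- Against it: the C–O bond of A5 is flanked by two benzyl groups, so oxidative addition and the final reductive elimination take place at a doubly ortho-substituted centre, outside the comfortable range of this coupling. The phenol behind A5 needs two benzyl groups ortho to its hydroxyl rather than between the methoxy groups, a selection the chosen route does not need. The boron of A7 is superfluous: it creates a stereocentre that must be erased by protodeboronation, and a chiral ligand is spent as a racemate.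
- Comparison: the chosen route concentrates its risk in one step with close precedent on quinol ethers and uses only bulk reagents.

**Alternative 3:** Ring A itself is cut at C1–C2 and C1–C6, with C1 supplied by carbon monoxide A3. In the forward sense, the 3-acetoxy-1,4-enyne A8 reacts with A3 under [Rh(CO)2Cl]2. A 1,2-acetoxy shift gives a rhodium vinylcarbene, CO insertion gives a dienylketene, and six-electron electrocyclisation followed by tautomerisation gives the resorcinol monoacetate A9.
- For it: every substituent of ring A is placed by the connectivity of an acyclic precursor, so no question of aromatic regiochemistry arises. The two ring A oxygens also emerge differentiated, which the chosen route achieves only through the monomethyl ether.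
- Against it: A8 is a tertiary propargylic acetate with three different arylalkyl arms and a trisubstituted alkene skipped relative to an anisyl ring. It is prone to ionisation and to alkene migration into conjugation, and it needs several C–C bond-forming steps of its own, so the difficulty moves from ring A to the precursor.
- Comparison: ring A is a plain resorcinol that can be bought. Building it from carbon monoxide costs at least three more steps than dearomatising it once.

Key step: step 4

Remark on the chemistry: the locants C1–C6 of ring A used in the text are those of the target and of dienone 4; the systematic names of 3 and 10 count the ring in the opposite direction. Compounds 4, 8 and 9 are racemic or diastereomeric mixtures, which is immaterial because their stereocentres are destroyed.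

## Route

**Step 1**
Reactants: 1 3-methoxyphenol; 2 4-methoxybenzyl alcohol (2.1 equiv)
Product: 3 5-methoxy-2,4-bis(4-methoxybenzyl)phenol
Conditions: Sc(OTf)3 (5 mol%), MeNO2, rt, slow addition of 2
Reagents that add atoms: none
Why: Two-fold Friedel–Crafts benzylation through the 4-methoxybenzyl cation; C4 and C6 of 1 are each ortho/para to both oxygen donors and unhindered, whereas C2 lies between the two oxygens. Benzylation of such rings is reversible under acid, which should favour the less crowded 4,6-pattern.

**Step 2**
Reactants: 3 5-methoxy-2,4-bis(4-methoxybenzyl)phenol
Product: 4 3,4-dimethoxy-4,6-bis(4-methoxybenzyl)cyclohexa-2,5-dien-1-one (racemic)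
Conditions: PhI(OAc)2 (1.1 equiv), MeOH, 0 °C; NaHCO3 work-up
Reagents that add atoms: methanol, CO
Why: Oxidative dearomatisation of a para-alkylphenol by a trivalent iodine reagent: ligand exchange at iodine and loss of iodobenzene give a phenoxonium ion, which methanol captures at C4, para to the oxygen and next to the C3 methoxy donor. The anisole rings are not oxidised under these conditions, and the C4 stereocentre forms as a racemate that is destroyed later.

**Step 3**
Reactants: 5 1-(2-bromoethyl)-3-methoxybenzene
Product: 6 2-(3-methoxyphenyl)ethylmagnesium bromide
Conditions: Mg turnings (I2 activation), THF, rt to 40 °C, slow addition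
Reagents that add atoms: magnesium, [Mg]
Why: Grignard formation by insertion of magnesium into a primary C–Br bond; slow addition keeps Wurtz coupling low, and the aryl methyl ether is inert.

**Step 4**
Reactants: 4 3,4-dimethoxy-4,6-bis(4-methoxybenzyl)cyclohexa-2,5-dien-1-one; 6 2-(3-methoxyphenyl)ethylmagnesium bromide (2 equiv)
Product: 10 5-methoxy-2,4-bis(4-methoxybenzyl)-3-[2-(3-methoxyphenyl)ethyl]phenol, via [2-(3-methoxyphenyl)ethyl]copper 7 (not isolated), via trimethylsilyl dienol ether 8 (not isolated), via cyclohexenone adduct 9 (not isolated)
Conditions: CuBr·SMe2 (1 equiv per 6), THF, −78 to −40 °C; Me3SiCl, then 4, −78 to −30 °C; aq. NH4Cl–NH3; then TsOH·H2O (cat.), MeOH–CH2Cl2, rt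
Reagents that add atoms: none
Why: Transmetalation of 6 to CuBr·SMe2 gives organocopper 7 with no free Grignard reagent left; 7 complexes the C5=C6 double bond of 4, bonds to C5 through a trivalent copper intermediate and, after reductive elimination, leaves an enolate that Me3SiCl captures as silyl dienol ether 8, the silyl chloride also speeding the addition so that it outruns electron transfer. The closest known reaction type is the copper-mediated 1,4-addition to 4-alkoxycyclohexa-2,5-dienones (para-quinol ethers) followed by loss of the alcohol, which gives meta-substituted phenols. No ring is closed. Site selectivity is the critical demand: C3 is the fully substituted β-carbon of a vinylogous ester and is deactivated by its methoxy donor, C5 is a β-CH, and the soft, weakly basic organocopper reagent avoids the carbonyl carbon. The new stereocentre at C5 (and the one at C6 in 9) forms without control as a diastereomer mixture relative to C4, which does not matter because all three carbons become sp2. Acid in methanol cleaves the O–Si bond to give ketone 9; in its C1=C6 enol the C4 methoxy group sits at the end of a 1,3-diene, so protonation and ionisation of this tertiary ether give a cyclohexadienyl cation spread over C4, C2 and C6, and loss of the C5 proton restores ring A as phenol 10. Aromatisation is irreversible and drives the preceding equilibria.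

**Step 5**
Reactants: 10 5-methoxy-2,4-bis(4-methoxybenzyl)-3-[2-(3-methoxyphenyl)ethyl]phenol
Product: 11 shanciguol, 4,6-bis(4-hydroxybenzyl)-5-[2-(3-hydroxyphenyl)ethyl]benzene-1,3-diol
Conditions: BBr3 (excess), CH2Cl2, −78 °C to rt; MeOH, then water
Reagents that add atoms: none
Why: Lewis-acid cleavage of the four aryl methyl ethers: boron coordinates each ether oxygen and bromide attacks the methyl group, after which aqueous work-up hydrolyses the aryl borates. The diarylmethane and bibenzyl C–C bonds should hold at low temperature.

## Compound list

1 | 3-methoxyphenol | COc1cccc(O)c1 | starting material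
2 | 4-methoxybenzyl alcohol | COc1ccc(CO)cc1 | starting material
3 | 5-methoxy-2,4-bis(4-methoxybenzyl)phenol | Oc1cc(OC)c(Cc2ccc(OC)cc2)cc1Cc1ccc(OC)cc1 | intermediate
4 | 3,4-dimethoxy-4,6-bis(4-methoxybenzyl)cyclohexa-2,5-dien-1-one (racemic) | O=C1C=C(OC)C(OC)(Cc2ccc(OC)cc2)C=C1Cc1ccc(OC)cc1 | intermediate
5 | 1-(2-bromoethyl)-3-methoxybenzene (2-(3-methoxyphenyl)ethyl bromide) | COc1cccc(CCBr)c1 | starting material
6 | 2-(3-methoxyphenyl)ethylmagnesium bromide | COc1cccc(CC[Mg]Br)c1 | intermediate
7 | [2-(3-methoxyphenyl)ethyl]copper (as its MgBr2 complex) | COc1cccc(CC[Cu])c1 | intermediate
8 | [[4,5-dimethoxy-2,4-bis(4-methoxybenzyl)-3-[2-(3-methoxyphenyl)ethyl]cyclohexa-1,5-dien-1-yl]oxy]trimethylsilane (racemic diastereomer mixture) | C[Si](C)(C)OC1=C(Cc2ccc(OC)cc2)C(CCc2cccc(OC)c2)C(OC)(Cc2ccc(OC)cc2)C(OC)=C1 | intermediate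
9 | 3,4-dimethoxy-4,6-bis(4-methoxybenzyl)-5-[2-(3-methoxyphenyl)ethyl]cyclohex-2-en-1-one (racemic diastereomer mixture) | O=C1C=C(OC)C(OC)(Cc2ccc(OC)cc2)C(CCc2cccc(OC)c2)C1Cc1ccc(OC)cc1 | intermediate
10 | 5-methoxy-2,4-bis(4-methoxybenzyl)-3-[2-(3-methoxyphenyl)ethyl]phenol | COc1ccc(Cc2c(O)cc(OC)c(Cc3ccc(OC)cc3)c2CCc2cccc(OC)c2)cc1 | intermediate
11 | shanciguol, 4,6-bis(4-hydroxybenzyl)-5-[2-(3-hydroxyphenyl)ethyl]benzene-1,3-diol | Oc1ccc(Cc2c(O)cc(O)c(Cc3ccc(O)cc3)c2CCc2cccc(O)c2)cc1 | target

## Step count and risks

Total step count: 5. Longest linear sequence: 4 steps (steps 1, 2, 4, 5); step 3 is a one-step side branch.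

**Step 4 (key step).**
- Electron transfer from the organocopper reagent to the dienone, followed by loss of methoxide, would rearomatise ring A reductively without forming the C–C bond.
- The addition itself may be slow, because C5 lies between the quaternary C4 and the substituted C6 and the enone is deactivated by the C3 methoxy donor; β-hydride elimination of 7 can then overtake it.
- In the acid stage, the cation could be captured by ring C in a Friedel–Crafts ring closure instead of losing the C5 proton.
- Fallback, setting out from 4 and 5: lithium metal in Et2O converts 5 into 2-(3-methoxyphenyl)ethyllithium F1. Dienone 4 is complexed at the carbonyl oxygen with MeAl(OAr)2 (Ar = 2,6-di-tert-butyl-4-methylphenyl) in toluene at −78 °C, and F1 is added. The bulky aluminium Lewis acid blocks the carbonyl carbon and activates the enone, so a reagent free of copper delivers the chain to C5, a known mode of 1,4-addition to quinol ethers. Aqueous work-up gives ketone 9, where the route is rejoined and the same acid treatment leads to 10.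

**Step 2.**
- Methanol may attack the phenoxonium ion at an ortho carbon instead of C4.
- The phenoxonium ion may lose a proton from the C4 benzylic CH2 group, giving a para-quinone methide that takes up methanol at the benzylic carbon.
- Adventitious acid may cause migration or loss of the C4 benzyl group in the dienone.
- Fallback, setting out from 3: Oxone with NaHCO3 in aqueous MeCN generates singlet oxygen, which adds at the para carbon of the phenol without a cationic intermediate, giving 4-hydroperoxy-3-methoxy-4,6-bis(4-methoxybenzyl)cyclohexa-2,5-dien-1-one F2. PPh3 reduces it to the para-quinol 4-hydroxy-3-methoxy-4,6-bis(4-methoxybenzyl)cyclohexa-2,5-dien-1-one F3, and MeI with Ag2O methylates the tertiary hydroxyl to return to 4.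

**Step 1.**
- Benzylation at C2, a third benzylation, alkylation of the anisyl rings of the product and acid-mediated transfer of benzyl groups can all erode the selectivity for the 4,6-pattern.
- Fallback, setting out from 1: two equivalents of NBS brominate C4 and C6 to give 2,4-dibromo-5-methoxyphenol F4. A two-fold Negishi coupling of F4 with commercial 4-methoxybenzylzinc chloride under Pd(OAc)2 and SPhos, which tolerates the free phenol, fixes both benzyl groups through the C–Br bonds and returns to 3.

**Step 5.**
- The HBr formed can cleave or shift the 4-hydroxybenzyl groups on the very electron-rich ring A by retro-Friedel–Crafts reaction.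
- Partially demethylated aryl borates may precipitate and stop the cleavage early.
- The pentaphenol may oxidise in air during work-up.
- Fallback, setting out from 10: excess NaSEt in DMF at about 140 °C removes the methyl groups by nucleophilic attack at carbon under basic conditions, where acid-driven benzyl transfer cannot occur. Acidification under argon gives 11 directly.

## Further compounds

F1 | step 4 | 2-(3-methoxyphenyl)ethyllithium | COc1cccc(CC[Li])c1
F2 | step 2 | 4-hydroperoxy-3-methoxy-4,6-bis(4-methoxybenzyl)cyclohexa-2,5-dien-1-one (racemic) | O=C1C=C(OC)C(OO)(Cc2ccc(OC)cc2)C=C1Cc1ccc(OC)cc1
F3 | step 2 | 4-hydroxy-3-methoxy-4,6-bis(4-methoxybenzyl)cyclohexa-2,5-dien-1-one (racemic) | O=C1C=C(OC)C(O)(Cc2ccc(OC)cc2)C=C1Cc1ccc(OC)cc1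
F4 | step 1 | 2,4-dibromo-5-methoxyphenol | COc1cc(O)c(Br)cc1Br
F0 | step 5 | none | none
A1 | alternative 1 | 2,4-dibromo-1,5-dimethoxy-3-[2-(3-methoxyphenyl)ethyl]benzene | COc1cccc(CCc2c(Br)c(OC)cc(OC)c2Br)c1
A2 | alternative 1 | 4-methoxyphenylboronic acid | COc1ccc(B(O)O)cc1
A3 | alternative 1 | carbon monoxide | [C-]#[O+]
A4 | alternative 1 | [4,6-dimethoxy-2-[2-(3-methoxyphenyl)ethyl]-1,3-phenylene]bis[(4-methoxyphenyl)methanone] | COc1ccc(C(=O)c2c(OC)cc(OC)c(C(=O)c3ccc(OC)cc3)c2CCc2cccc(OC)c2)cc1
A5 | alternative 2 | 3,5-dimethoxy-2,6-bis(4-methoxybenzyl)phenyl trifluoromethanesulfonate | COc1ccc(Cc2c(OC)cc(OC)c(Cc3ccc(OC)cc3)c2OS(=O)(=O)C(F)(F)F)cc1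
A6 | alternative 2 | lithium (3-methoxyphenyl)(vinyl)(pinacolato)borate | [Li+].C=C[B-]1(c2cccc(OC)c2)OC(C)(C)C(C)(C)O1
A7 | alternative 2 | 2-[2-[3,5-dimethoxy-2,6-bis(4-methoxybenzyl)phenyl]-1-(3-methoxyphenyl)ethyl]-4,4,5,5-tetramethyl-1,3,2-dioxaborolane (racemic) | COc1ccc(Cc2c(OC)cc(OC)c(Cc3ccc(OC)cc3)c2CC(B2OC(C)(C)C(C)(C)O2)c2cccc(OC)c2)cc1
A8 | alternative 3 | 3-(4-methoxybenzyl)-6-(4-methoxyphenyl)-4-[2-(3-methoxyphenyl)ethyl]hex-4-en-1-yn-3-yl acetate (racemic, alkene geometry not specified) | C#CC(OC(C)=O)(Cc1ccc(OC)cc1)C(CCc1cccc(OC)c1)=CCc1ccc(OC)cc1
A9 | alternative 3 | 5-hydroxy-2,4-bis(4-methoxybenzyl)-3-[2-(3-methoxyphenyl)ethyl]phenyl acetate | COc1ccc(Cc2c(O)cc(OC(C)=O)c(Cc3ccc(OC)cc3)c2CCc2cccc(OC)c2)cc1
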